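The route rests on cutting ring B across B2–B3 and B4–B5. The oxygenated carbon B3 and its unsubstituted neighbour B4 form a two-carbon unit that (triisopropylsilyloxy)acetylene can deliver, while B2, B1, B6 and B5 map onto C3–C6 of a 5-aroyl-2-pyrone. In one operation an inverse-electron-demand Diels–Alder addition and loss of CO2 close ring B, aromatize it and place the masked phenol para to the future B6 benzyl group. The precursor is a 2-pyrone whose C4 carries the ethylene bridge with the complete, benzyl-protected ring A and whose C5 carries a 4-(benzyloxy)benzoyl group, later reduced to the B6 benzyl unit.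

Key step: step 12

Remark: the target is achiral, so no stereocentre has to be set. The parent lithium ynolate 20 is assumed to silylate on oxygen with i-Pr3SiOTf as substituted ynolates do, and 21 is used freshly prepared.

Step 1
Reactants: 1 3-hydroxy-5-methoxybenzaldehyde
Product: 2 3-(benzyloxy)-5-methoxybenzaldehyde
Conditions: BnBr, K2CO3, DMF, 25 °C
Reagents that add atoms: benzyl bromide BrCc1ccccc1
Why: Williamson ether synthesis of the phenoxide with benzyl bromide; benzyl is chosen because it leaves at the end together with the other three benzyl ethers.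

Step 2
Reactants: 2 3-(benzyloxy)-5-methoxybenzaldehyde
Product: 3 3-(benzyloxy)-2,6-dibromo-5-methoxybenzaldehyde
Conditions: NBS (2.2 equiv), MeCN, 25→50 °C
Reagents that add atoms: N-bromosuccinimide O=C1CCC(=O)N1Br
Why: Electrophilic aromatic bromination, in which C2 and C6 are each ortho to one alkoxy group and para to the other while C4 is flanked and shielded by both alkoxy groups, so two equivalents should stop at the 2,6-dibromide.

Step 3
Reactants: 3 3-(benzyloxy)-2,6-dibromo-5-methoxybenzaldehyde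
Product: 4 [3-(benzyloxy)-2,6-dibromo-5-methoxyphenyl]methanol
Conditions: NaBH4, MeOH/THF, 0 °C
Reagents that add atoms: none
Why: Hydride reduction of the aldehyde by NaBH4 leaves aryl bromides and the benzyl ether untouched and removes the one group that a benzylic zinc reagent would attack later.

Step 4
Reactants: 4 [3-(benzyloxy)-2,6-dibromo-5-methoxyphenyl]methanol
Product: 5 1-(benzyloxy)-2,4-dibromo-3-(bromomethyl)-5-methoxybenzene
Conditions: CBr4, PPh3, CH2Cl2, 0 °C
Reagents that add atoms: carbon tetrabromide BrC(Br)(Br)Br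
Why: Appel reaction of the primary benzylic alcohol under neutral conditions that do not disturb the benzyl ether.

Step 5
Reactants: 5 1-(benzyloxy)-2,4-dibromo-3-(bromomethyl)-5-methoxybenzene; 6 1-(trimethylsilyl)propyne
Product: 8 {4-[3-(benzyloxy)-2,6-dibromo-5-methoxyphenyl]but-1-yn-1-yl}trimethylsilane, via silylpropargyllithium 7 (not isolated)
Conditions: 6 (1.3 equiv), n-BuLi (1.2 equiv), THF, −78 °C; then 5, −78→−20 °C
Reagents that add atoms: none
Why: SN2 alkylation of the lithiated silylpropyne, which reacts at its CH2 end with primary benzylic bromides and is too stabilized to exchange with the aryl bromides at low temperature.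

Step 6
Reactants: 8 {4-[3-(benzyloxy)-2,6-dibromo-5-methoxyphenyl]but-1-yn-1-yl}trimethylsilane; 9 4-(benzyloxy)benzyl chloride
Product: 11 {4-[3-(benzyloxy)-2,6-bis[4-(benzyloxy)benzyl]-5-methoxyphenyl]but-1-yn-1-yl}trimethylsilane, via benzylic zinc chloride 10 (not isolated)
Conditions: 9 (3 equiv), Zn dust, LiCl, THF, 25 °C; then 8, Pd(OAc)2 (5 mol%), SPhos (10 mol%), 25→50 °C
Reagents that add atoms: none
Why: Double Negishi coupling, in which zinc inserts into the benzylic C–Cl bond in the presence of LiCl and the Pd(OAc)2/SPhos catalyst is active enough for both di-ortho-substituted aryl bromides, the silyl-capped alkyne being inert.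

Step 7
Reactants: 11 {4-[3-(benzyloxy)-2,6-bis[4-(benzyloxy)benzyl]-5-methoxyphenyl]but-1-yn-1-yl}trimethylsilane
Product: 12 1-(benzyloxy)-2,4-bis[4-(benzyloxy)benzyl]-3-(but-3-yn-1-yl)-5-methoxybenzene
Conditions: K2CO3 (cat.), MeOH/THF, 25 °C
Reagents that add atoms: none
Why: Carbonate-catalysed methanolysis of the alkynyl C–Si bond (protodesilylation) is selective because the molecule holds no other silyl or base-labile group.

Step 8
Reactants: 12 1-(benzyloxy)-2,4-bis[4-(benzyloxy)benzyl]-3-(but-3-yn-1-yl)-5-methoxybenzene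
Product: 14 methyl 5-{3-(benzyloxy)-2,6-bis[4-(benzyloxy)benzyl]-5-methoxyphenyl}pent-2-ynoate, via lithium acetylide 13 (not isolated)
Conditions: n-BuLi, THF, −78 °C; then ClCO2Me, −78→0 °C
Reagents that add atoms: methyl chloroformate COC(Cl)=O
Why: Deprotonation of the terminal alkyne, by far the most acidic C–H, and C-acylation of the lithium acetylide with the chloroformate give the alkynoate.

Step 9
Reactants: 15 4-(benzyloxy)acetophenone
Product: 16 sodium (1Z)-3-[4-(benzyloxy)phenyl]-3-oxoprop-1-en-1-olate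
Conditions: HCO2Et, NaH, THF, 0→25 °C; salt collected by filtration
Reagents that add atoms: ethyl formate CCOC=O; sodium hydride [Na+].[H-]
Why: Crossed Claisen condensation of the methyl ketone enolate with ethyl formate is driven by formation of the stable sodium enolate, which also avoids handling the self-condensing free keto aldehyde.

Step 10
Reactants: 14 methyl 5-{3-(benzyloxy)-2,6-bis[4-(benzyloxy)benzyl]-5-methoxyphenyl}pent-2-ynoate; 16 sodium (1Z)-3-[4-(benzyloxy)phenyl]-3-oxoprop-1-en-1-olate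
Product: 18 5-[4-(benzyloxy)benzoyl]-4-(2-{3-(benzyloxy)-2,6-bis[4-(benzyloxy)benzyl]-5-methoxyphenyl}ethyl)-2H-pyran-2-one, via sodium dienolate 17 (not isolated)
Conditions: 16 (2 equiv), DMSO, 25→50 °C; then AcOH, 80 °C
Reagents that add atoms: none
Why: Michael addition of the 1,3-dicarbonyl anion to the β-carbon of the alkynoate followed by lactonization is the classical pyrone synthesis from alkynoates and 1,3-dicarbonyl compounds, and the unhindered formyl enolate oxygen should close onto the ester, so C6 stays unsubstituted and the aroyl group sits at C5.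

Step 11
Reactants: 19 3-phenylisoxazole
Product: 21 (ethynyloxy)triisopropylsilane, via lithium ethynolate 20 (not isolated)
Conditions: n-BuLi, THF, −78 °C; then i-Pr3SiOTf, −78→0 °C; rapid filtration through silica in pentane
Reagents that add atoms: triisopropylsilyl trifluoromethanesulfonate CC(C)[Si](OS(=O)(=O)C(F)(F)F)(C(C)C)C(C)C
Why: Deprotonation at C5 of the 3-substituted isoxazole triggers fragmentation to benzonitrile and the ynolate, and the hard, bulky silyl triflate should trap the ynolate on oxygen as in the known O-silylation of ynolates to siloxyalkynes.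

Step 12
Reactants: 18 5-[4-(benzyloxy)benzoyl]-4-(2-{3-(benzyloxy)-2,6-bis[4-(benzyloxy)benzyl]-5-methoxyphenyl}ethyl)-2H-pyran-2-one; 21 (ethynyloxy)triisopropylsilane
Product: 23 [4-(benzyloxy)phenyl][2-(2-{3-(benzyloxy)-2,6-bis[4-(benzyloxy)benzyl]-5-methoxyphenyl}ethyl)-4-(triisopropylsilyloxy)phenyl]methanone, via bicyclic lactone 22 (not isolated)
Conditions: 21 (3 equiv), PhMe, 90 °C, sealed tube, Ar
Reagents that add atoms: none
Why: The 5-aroyl group lowers the LUMO of the pyrone diene, so the electron-rich siloxyalkyne adds across C3 and C6 in an asynchronous inverse-electron-demand [4+2] cycloaddition, bond formation at C6 running ahead, to give the bridged 2-oxabicyclo[2.2.2]octadienone 22. Retro-Diels–Alder loss of CO2 from 22 then forms the benzene ring irreversibly. The closest known reaction type is the cycloaddition of acyl- or alkoxycarbonyl-substituted 2-pyrones with ynamines, alkoxyalkynes, siloxyalkynes or ketene acetals with extrusion of CO2. Ring B is closed as a six-membered carbocycle by intermolecular [4+2] addition, B2–B3 and B4–B5 both being made in that event. The two bridgehead centres of 22 vanish on aromatization, so no stereocentre has to be controlled. Regioselectivity is the one selectivity required and polarity matching provides it: C6, the β-position of the aroyl enone, takes the unsubstituted alkyne carbon and the silyloxy-bearing carbon bonds to C3, so the oxygen ends up 1,4 to the ketone-bearing carbon and 1,3 to the bridge.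

Step 13
Reactants: 23 [4-(benzyloxy)phenyl][2-(2-{3-(benzyloxy)-2,6-bis[4-(benzyloxy)benzyl]-5-methoxyphenyl}ethyl)-4-(triisopropylsilyloxy)phenyl]methanone
Product: 24 {4-[4-(benzyloxy)benzyl]-3-(2-{3-(benzyloxy)-2,6-bis[4-(benzyloxy)benzyl]-5-methoxyphenyl}ethyl)phenoxy}triisopropylsilane
Conditions: Et3SiH (3 equiv), BF3·OEt2 (promoter), CH2Cl2/MeCN, 0→25 °C
Reagents that add atoms: none
Why: Ionic hydrogenation, in which the Lewis acid activates the doubly para-oxygenated diaryl ketone and Et3SiH delivers hydride first to the carbonyl and then to the strongly stabilized diarylmethyl cation, gives the methylene group without touching benzyl or silyl ethers.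

Step 14
Reactants: 24 {4-[4-(benzyloxy)benzyl]-3-(2-{3-(benzyloxy)-2,6-bis[4-(benzyloxy)benzyl]-5-methoxyphenyl}ethyl)phenoxy}triisopropylsilane
Product: 25 4-[4-(benzyloxy)benzyl]-3-(2-{3-(benzyloxy)-2,6-bis[4-(benzyloxy)benzyl]-5-methoxyphenyl}ethyl)phenol
Conditions: Bu4NF, AcOH, THF, 0 °C
Reagents that add atoms: none
Why: Fluoride-induced cleavage of the aryl silyl ether, buffered with acetic acid, unmasks the ring B phenol and leaves methyl and benzyl ethers intact.

Step 15
Reactants: 25 4-[4-(benzyloxy)benzyl]-3-(2-{3-(benzyloxy)-2,6-bis[4-(benzyloxy)benzyl]-5-methoxyphenyl}ethyl)phenol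
Product: 26 4-(4-hydroxybenzyl)-3-{2-[3-hydroxy-2,6-bis(4-hydroxybenzyl)-5-methoxyphenyl]ethyl}phenol (CNP0147493.0)
Conditions: H2 (1 atm), 10% Pd/C, EtOAc/MeOH, 25 °C
Reagents that add atoms: none
Why: Catalytic hydrogenolysis cleaves the four O-benzyl bonds, while the methyl ether and the diarylmethane C–C bonds are stable under these conditions.

Compound list

1 | 3-hydroxy-5-methoxybenzaldehyde | COc1cc(O)cc(C=O)c1 | starting material
2 | 3-(benzyloxy)-5-methoxybenzaldehyde | COc1cc(OCc2ccccc2)cc(C=O)c1 | intermediate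
3 | 3-(benzyloxy)-2,6-dibromo-5-methoxybenzaldehyde | COc1cc(OCc2ccccc2)c(Br)c(C=O)c1Br | intermediate
4 | [3-(benzyloxy)-2,6-dibromo-5-methoxyphenyl]methanol | COc1cc(OCc2ccccc2)c(Br)c(CO)c1Br | intermediate
5 | 1-(benzyloxy)-2,4-dibromo-3-(bromomethyl)-5-methoxybenzene | COc1cc(OCc2ccccc2)c(Br)c(CBr)c1Br | intermediate
6 | 1-(trimethylsilyl)propyne | CC#C[Si](C)(C)C | starting material
7 | [3-(trimethylsilyl)prop-2-yn-1-yl]lithium | [Li]CC#C[Si](C)(C)C | intermediate (not isolated)
8 | {4-[3-(benzyloxy)-2,6-dibromo-5-methoxyphenyl]but-1-yn-1-yl}trimethylsilane | COc1cc(OCc2ccccc2)c(Br)c(CCC#C[Si](C)(C)C)c1Br | intermediate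
9 | 4-(benzyloxy)benzyl chloride | ClCc1ccc(OCc2ccccc2)cc1 | starting material
10 | [4-(benzyloxy)benzyl]zinc chloride | Cl[Zn]Cc1ccc(OCc2ccccc2)cc1 | intermediate (not isolated)
11 | {4-[3-(benzyloxy)-2,6-bis[4-(benzyloxy)benzyl]-5-methoxyphenyl]but-1-yn-1-yl}trimethylsilane | COc1cc(OCc2ccccc2)c(Cc2ccc(OCc3ccccc3)cc2)c(CCC#C[Si](C)(C)C)c1Cc1ccc(OCc2ccccc2)cc1 | intermediate
12 | 1-(benzyloxy)-2,4-bis[4-(benzyloxy)benzyl]-3-(but-3-yn-1-yl)-5-methoxybenzene | C#CCCc1c(Cc2ccc(OCc3ccccc3)cc2)c(OCc2ccccc2)cc(OC)c1Cc1ccc(OCc2ccccc2)cc1 | intermediate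
13 | lithium acetylide of 12 | [Li]C#CCCc1c(Cc2ccc(OCc3ccccc3)cc2)c(OCc2ccccc2)cc(OC)c1Cc1ccc(OCc2ccccc2)cc1 | intermediate (not isolated)
14 | methyl 5-{3-(benzyloxy)-2,6-bis[4-(benzyloxy)benzyl]-5-methoxyphenyl}pent-2-ynoate | COC(=O)C#CCCc1c(Cc2ccc(OCc3ccccc3)cc2)c(OCc2ccccc2)cc(OC)c1Cc1ccc(OCc2ccccc2)cc1 | intermediate
15 | 4-(benzyloxy)acetophenone | CC(=O)c1ccc(OCc2ccccc2)cc1 | starting material
16 | sodium (1Z)-3-[4-(benzyloxy)phenyl]-3-oxoprop-1-en-1-olate (drawn as the chelated Z enolate) | [Na+].[O-]/C=C\C(=O)c1ccc(OCc2ccccc2)cc1 | intermediate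
17 | sodium dienolate of methyl 4-[4-(benzyloxy)benzoyl]-3-(2-{3-(benzyloxy)-2,6-bis[4-(benzyloxy)benzyl]-5-methoxyphenyl}ethyl)-5-oxopent-2-enoate (delocalized anion, double-bond geometry mobile) | [Na+].[O-]C=C(C(=O)c1ccc(OCc2ccccc2)cc1)C(CCc1c(Cc2ccc(OCc3ccccc3)cc2)c(OCc2ccccc2)cc(OC)c1Cc1ccc(OCc2ccccc2)cc1)=CC(=O)OC | intermediate (not isolated)
18 | 5-[4-(benzyloxy)benzoyl]-4-(2-{3-(benzyloxy)-2,6-bis[4-(benzyloxy)benzyl]-5-methoxyphenyl}ethyl)-2H-pyran-2-one | O=c1cc(CCc2c(Cc3ccc(OCc4ccccc4)cc3)c(OCc3ccccc3)cc(OC)c2Cc2ccc(OCc3ccccc3)cc2)c(C(=O)c2ccc(OCc3ccccc3)cc2)co1 | intermediate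
19 | 3-phenylisoxazole | c1ccc(-c2ccon2)cc1 | starting material
20 | lithium ethynolate | [Li+].[O-]C#C | intermediate (not isolated)
21 | (ethynyloxy)triisopropylsilane | C#CO[Si](C(C)C)(C(C)C)C(C)C | intermediate
22 | 6-[4-(benzyloxy)benzoyl]-5-(2-{3-(benzyloxy)-2,6-bis[4-(benzyloxy)benzyl]-5-methoxyphenyl}ethyl)-8-(triisopropylsilyloxy)-2-oxabicyclo[2.2.2]octa-5,7-dien-3-one (racemic, one enantiomer drawn) | O=C1O[C@@H]2C=C(O[Si](C(C)C)(C(C)C)C(C)C)[C@H]1C(CCc3c(Cc4ccc(OCc5ccccc5)cc4)c(OCc4ccccc4)cc(OC)c3Cc3ccc(OCc4ccccc4)cc3)=C2C(=O)c1ccc(OCc2ccccc2)cc1 | intermediate (not isolated)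
23 | [4-(benzyloxy)phenyl][2-(2-{3-(benzyloxy)-2,6-bis[4-(benzyloxy)benzyl]-5-methoxyphenyl}ethyl)-4-(triisopropylsilyloxy)phenyl]methanone | CC(C)[Si](Oc1ccc(C(=O)c2ccc(OCc3ccccc3)cc2)c(CCc2c(Cc3ccc(OCc4ccccc4)cc3)c(OCc3ccccc3)cc(OC)c2Cc2ccc(OCc3ccccc3)cc2)c1)(C(C)C)C(C)C | intermediate
24 | {4-[4-(benzyloxy)benzyl]-3-(2-{3-(benzyloxy)-2,6-bis[4-(benzyloxy)benzyl]-5-methoxyphenyl}ethyl)phenoxy}triisopropylsilane | CC(C)[Si](Oc1ccc(Cc2ccc(OCc3ccccc3)cc2)c(CCc2c(Cc3ccc(OCc4ccccc4)cc3)c(OCc3ccccc3)cc(OC)c2Cc2ccc(OCc3ccccc3)cc2)c1)(C(C)C)C(C)C | intermediate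
25 | 4-[4-(benzyloxy)benzyl]-3-(2-{3-(benzyloxy)-2,6-bis[4-(benzyloxy)benzyl]-5-methoxyphenyl}ethyl)phenol | Oc1ccc(Cc2ccc(OCc3ccccc3)cc2)c(CCc2c(Cc3ccc(OCc4ccccc4)cc3)c(OCc3ccccc3)cc(OC)c2Cc2ccc(OCc3ccccc3)cc2)c1 | intermediate
26 | 4-(4-hydroxybenzyl)-3-{2-[3-hydroxy-2,6-bis(4-hydroxybenzyl)-5-methoxyphenyl]ethyl}phenol | COc1cc(O)c(Cc2ccc(O)cc2)c(CCc2cc(O)ccc2Cc2ccc(O)cc2)c1Cc1ccc(O)cc1 | target

Total step count: 15. Longest linear sequence: 13 steps (steps 1–8, 10, 12–15, from compound 1).

Steps most likely to fail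

Step 12. The terminal siloxyalkyne may decompose (rearrangement to a silylketene, hydrolysis) faster than it adds to the hindered and only moderately electron-poor pyrone, or the addition may lose regiocontrol. The fallback sets out from pyrone 18 and comes back to the route at phenol 25. The alkyne is replaced by an alkene of the same polarity at the acid oxidation level: 1,1-bis(trimethylsilyloxy)ethene F1, made from trimethylsilyl acetate with LiN(i-Pr)2 and Me3SiCl, should add across C3 and C6 of 18 in the same regiochemical sense (PhMe, 25–80 °C). Loss of CO2 and 1,2-elimination of trimethylsilanol from the resulting dihydroarene would give the aryl trimethylsilyl ether of [4-(benzyloxy)phenyl][2-(2-arylethyl)-4-hydroxyphenyl]methanone F2, which aqueous methanolic work-up hydrolyses to the phenol ketone [4-(benzyloxy)phenyl][2-(2-{3-(benzyloxy)-2,6-bis[4-(benzyloxy)benzyl]-5-methoxyphenyl}ethyl)-4-hydroxyphenyl]methanone F3. Ionic hydrogenation of F3 (Et3SiH, BF3·OEt2, CH2Cl2/MeCN) then gives 25. This fallback also removes the dependence on 21, should its preparation in step 11 prove unreliable.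

Step 10. Conjugate addition to the β-alkyl alkynoate may be slow and be overtaken by base-induced isomerization of the alkynoate or by self-condensation of the keto aldehyde, or ring closure may take place through the ketone oxygen. The fallback sets out from alkynoate 14 and comes back at dienolate 17. Hydroiodination of 14 (NaI, AcOH, 70 °C) should give, by anti addition, methyl (2Z)-3-iodo-5-{3-(benzyloxy)-2,6-bis[4-(benzyloxy)benzyl]-5-methoxyphenyl}pent-2-enoate F4. Salt 16 (2 equiv, the second as base; DMSO, 25–50 °C, CuI as catalyst if needed) then replaces iodide by addition–elimination with retention of the double-bond geometry. This gives 17 already in the Z geometry that ring closure needs, and acidification as in step 10 gives 18.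

Step 6. Oxidative addition into the electron-rich, di-ortho-substituted C–Br bonds may be slow, so that the second coupling stalls and reductive debromination or homocoupling of the zinc reagent takes over. The fallback sets out from dibromide 8 and comes back at 11. Twofold bromine–lithium exchange (t-BuLi, THF, −78 °C) and addition of the dilithiated arene to 4-(benzyloxy)benzaldehyde should give the bis(diarylmethanol) {3-(benzyloxy)-5-methoxy-2-[4-(trimethylsilyl)but-3-yn-1-yl]-1,3-phenylene... }diol, named simply as the diol of 11, F5, as a mixture of diastereomers. Ionic hydrogenation of both benzylic alcohols (Et3SiH, CF3CO2H, CH2Cl2, 0 °C) removes the two stereocentres and gives 11.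

Further compounds

F1 | step 12 | 1,1-bis(trimethylsilyloxy)ethene | C=C(O[Si](C)(C)C)O[Si](C)(C)C
F2 | step 12 | [4-(benzyloxy)phenyl][2-(2-{3-(benzyloxy)-2,6-bis[4-(benzyloxy)benzyl]-5-methoxyphenyl}ethyl)-4-(trimethylsilyloxy)phenyl]methanone | C[Si](C)(C)Oc1ccc(C(=O)c2ccc(OCc3ccccc3)cc2)c(CCc2c(Cc3ccc(OCc4ccccc4)cc3)c(OCc3ccccc3)cc(OC)c2Cc2ccc(OCc3ccccc3)cc2)c1
F3 | step 12 | [4-(benzyloxy)phenyl][2-(2-{3-(benzyloxy)-2,6-bis[4-(benzyloxy)benzyl]-5-methoxyphenyl}ethyl)-4-hydroxyphenyl]methanone | Oc1ccc(C(=O)c2ccc(OCc3ccccc3)cc2)c(CCc2c(Cc3ccc(OCc4ccccc4)cc3)c(OCc3ccccc3)cc(OC)c2Cc2ccc(OCc3ccccc3)cc2)c1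
F4 | step 10 | methyl (2Z)-3-iodo-5-{3-(benzyloxy)-2,6-bis[4-(benzyloxy)benzyl]-5-methoxyphenyl}pent-2-enoate | COC(=O)/C=C(\I)CCc1c(Cc2ccc(OCc3ccccc3)cc2)c(OCc2ccccc2)cc(OC)c1Cc1ccc(OCc2ccccc2)cc1
F5 | step 6 | {4-[3-(benzyloxy)-2,6-bis{[4-(benzyloxy)phenyl](hydroxy)methyl}-5-methoxyphenyl]but-1-yn-1-yl}trimethylsilane (mixture of diastereomers, centres removed in the next operation) | COc1cc(OCc2ccccc2)c(C(O)c2ccc(OCc3ccccc3)cc2)c(CCC#C[Si](C)(C)C)c1C(O)c1ccc(OCc2ccccc2)cc1
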